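**Retrosynthetic overview**
1. Target 19 ⇐ hydroquinone keto nitrile 17 ⇐ dimethyl ether 16 (Pinner methanolysis; BBr3). The nitrile serves as the carboxyl surrogate because, unlike an ester, its linear geometry cannot reach the cationic centres.
2. 16 ⇐ acyclic epoxy diene 14 in one cationic cascade: epoxide opening at chain C11, ring A first (C11–C6 bond), ring B second (C7–C2 bond), then five 1,2-shifts (H, Me, H, Me, H) that end in the ketone.
3. 14 ⇐ allylic alcohol 11 by Sharpless epoxidation and triflate displacement with LiCH2CN.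
4. 11 ⇐ nerol 1 (its Z-alkene later fixes C8), 4-methoxy-2-methylphenol 3 and prenyl chloride 8, by phenoxide C-allylation, two SeO2 oxidations and one allylbarium coupling.

Assumption: chain carbons are numbered C1 (benzylic) to C14 (nitrile or ester carbon); chain C11, C10, C6, C7, C2, C3 become decalin C4, C3, C5, C10, C9, C8; α/β refer to the decalin drawn with ring A on the left and C10 at the top of the fusion, β toward the viewer.

**Step 1**
Reactants: 1 nerol
Product: 2 neryl bromide
Conditions: PBr3 (0.4 equiv), Et2O, −10 °C, 30 min; used crude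
Reagents that add atoms: phosphorus tribromide, BrP(Br)Br
Why: SN2-type bromination of a primary allylic alcohol at low temperature keeps the (2Z) geometry and forms no stereocenter.

**Step 2**
Reactants: 3 4-methoxy-2-methylphenol; 2 neryl bromide
Product: 5 1-[(2Z)-3,7-dimethylocta-2,6-dien-1-yl]-2,5-dimethoxy-3-methylbenzene, via 2-neryl-4-methoxy-6-methylphenol 4 (not isolated)
Conditions: NaH (1 equiv per phenol), toluene, 0 °C to rt; 2 (0.5 equiv), rt, 16 h; then NaH, MeI, DMF, 0 °C to rt
Reagents that add atoms: iodomethane, CI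
Why: ortho-C-allylation of a sodium phenoxide in a non-polar solvent (SN2 at the primary allylic bromide; C6 is the only free ortho position and para is blocked) followed by Williamson O-methylation leaves the Z-alkene untouched.

**Step 3**
Reactants: 5 1-[(2Z)-3,7-dimethylocta-2,6-dien-1-yl]-2,5-dimethoxy-3-methylbenzene
Product: 6 (2E,6Z)-8-(2,5-dimethoxy-3-methylphenyl)-2,6-dimethylocta-2,6-dien-1-ol
Conditions: SeO2 (0.5 equiv), t-BuOOH (3 equiv), salicylic acid (0.1 equiv), CH2Cl2, 0 °C to rt
Reagents that add atoms: tert-butyl hydroperoxide, CC(C)(C)OO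
Why: SeO2-catalysed allylic oxidation (ene reaction then [2,3]-sigmatropic shift) attacks the (E)-methyl of the terminal isopropylidene group, which sets the E geometry of that alkene.

**Step 4**
Reactants: 6 (2E,6Z)-8-(2,5-dimethoxy-3-methylphenyl)-2,6-dimethylocta-2,6-dien-1-ol
Product: 7 1-[(2Z,6E)-8-bromo-3,7-dimethylocta-2,6-dien-1-yl]-2,5-dimethoxy-3-methylbenzene
Conditions: PBr3 (0.4 equiv), Et2O, −20 to 0 °C; used crude
Reagents that add atoms: phosphorus tribromide, BrP(Br)Br
Why: SN2-type bromination of the primary allylic alcohol proceeds without allylic transposition, so both alkene geometries are kept.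

**Step 5**
Reactants: 7 1-[(2Z,6E)-8-bromo-3,7-dimethylocta-2,6-dien-1-yl]-2,5-dimethoxy-3-methylbenzene; 8 prenyl chloride
Product: 10 2,5-dimethoxy-3-methyl-1-[(2Z,6E)-3,7,11-trimethyldodeca-2,6,10-trien-1-yl]benzene, via prenylbarium chloride 9 (not isolated)
Conditions: BaI2, lithium biphenylide Li(C12H10) (2 equiv), THF, rt (activated Ba); 8, −78 °C; then 7, −78 °C
Reagents that add atoms: none
Why: allylbarium–allyl halide cross-coupling (Yamamoto) joins the two allylic carbons α to α′ with retention of alkene geometry, giving the linear 1,5-diene without a new stereocenter.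

**Step 6**
Reactants: 10 2,5-dimethoxy-3-methyl-1-[(2Z,6E)-3,7,11-trimethyldodeca-2,6,10-trien-1-yl]benzene
Product: 11 (2E,6E,10Z)-12-(2,5-dimethoxy-3-methylphenyl)-2,6,10-trimethyldodeca-2,6,10-trien-1-ol
Conditions: SeO2 (0.5 equiv), t-BuOOH (3 equiv), salicylic acid (0.1 equiv), CH2Cl2, 0 °C to rt
Reagents that add atoms: tert-butyl hydroperoxide, CC(C)(C)OO
Why: the same SeO2 allylic oxidation again selects the (E)-methyl of the terminal isopropylidene group, giving the (E)-2-methylallylic alcohol needed for directed epoxidation.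

**Step 7**
Reactants: 11 (2E,6E,10Z)-12-(2,5-dimethoxy-3-methylphenyl)-2,6,10-trimethyldodeca-2,6,10-trien-1-ol
Product: 12 [(2R,3R)-3-[(3E,7Z)-9-(2,5-dimethoxy-3-methylphenyl)-3,7-dimethylnona-3,7-dien-1-yl]-2-methyloxiran-2-yl]methanol
Conditions: Ti(OiPr)4 (0.1 equiv), D-(−)-diethyl tartrate (0.12 equiv), t-BuOOH (2 equiv), 4 Å sieves, CH2Cl2, −20 °C
Reagents that add atoms: tert-butyl hydroperoxide, CC(C)(C)OO
Why: Sharpless asymmetric epoxidation touches only the allylic-alcohol alkene, and D-(−)-tartrate delivers oxygen to the face that gives the (2R,3R)-epoxide (chain C11 and C10 both R), the mirror image of the (2S,3S) result known for (E)-2-methyl-2-alkenols with L-(+)-tartrate.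

**Step 8**
Reactants: 12 [(2R,3R)-3-[(3E,7Z)-9-(2,5-dimethoxy-3-methylphenyl)-3,7-dimethylnona-3,7-dien-1-yl]-2-methyloxiran-2-yl]methanol
Product: 14 3-[(2R,3R)-3-[(3E,7Z)-9-(2,5-dimethoxy-3-methylphenyl)-3,7-dimethylnona-3,7-dien-1-yl]-2-methyloxiran-2-yl]propanenitrile, via epoxy triflate 13 (not isolated)
Conditions: Tf2O (1.1 equiv), 2,6-lutidine (1.5 equiv), CH2Cl2, −78 °C; then LiCH2CN (3 equiv, from MeCN and n-BuLi), THF, −78 °C
Reagents that add atoms: lithioacetonitrile (from acetonitrile and n-BuLi), [Li]CC#N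
Why: triflation followed by SN2 displacement with lithioacetonitrile at −78 °C, where the primary triflate (no β-hydrogen, so no elimination) reacts far faster than the trisubstituted epoxide, leaves both epoxide stereocenters untouched.

**Step 9**
Reactants: 14 3-[(2R,3R)-3-[(3E,7Z)-9-(2,5-dimethoxy-3-methylphenyl)-3,7-dimethylnona-3,7-dien-1-yl]-2-methyloxiran-2-yl]propanenitrile
Product: 16 3-[(1S,4aR,5S,6S,8aR)-5-[(2,5-dimethoxy-3-methylphenyl)methyl]-5,6,8a-trimethyl-2-oxodecahydronaphthalen-1-yl]propanenitrile, via decalin C8 carbocation 15 (not isolated)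
Conditions: BF3·OEt2 (3 equiv), CH2Cl2 (5 mM), −78 to −10 °C, 3 h; aq. NaHCO3
Reagents that add atoms: none
Why: Proposed new method: BF3 opens the epoxide at its tertiary carbon with anti attack by the (6E)-alkene and then the (2Z)-alkene through a chair–chair fold (ring A, then ring B), giving trans-decalin cation 15 with the oxygen equatorial, the C4 methyl axial (it was cis to the chain on the E-epoxide) and, because of the Z-alkene, the arylmethyl group axial and H9 on the face of the C10 methyl; five suprafacial 1,2-shifts (H9→C8, 10-Me→C9, H5→C10, 4-Me→C5, H3→C4) then carry the charge to C4, where the last hydride shift from the carbinol carbon is an irreversible semipinacol step that forms the ketone, so that the (R)-epoxide carbon fixes the absolute configuration, the Z-alkene fixes the 8-methyl trans to the 9-methyl, and the C4 side chain ends equatorial (also the thermodynamic epimer); the closest known reaction types are epoxy-polyene cyclization, the BF3-promoted drimane-to-avarane (friedo) rearrangement of aryl sesquiterpenoids, and the friedelin-type hydride-shift termination.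

**Step 10**
Reactants: 16 3-[(1S,4aR,5S,6S,8aR)-5-[(2,5-dimethoxy-3-methylphenyl)methyl]-5,6,8a-trimethyl-2-oxodecahydronaphthalen-1-yl]propanenitrile
Product: 17 3-[(1S,4aR,5S,6S,8aR)-5-[(2,5-dihydroxy-3-methylphenyl)methyl]-5,6,8a-trimethyl-2-oxodecahydronaphthalen-1-yl]propanenitrile
Conditions: BBr3 (5 equiv), CH2Cl2, −78 to 0 °C; ice water
Reagents that add atoms: none
Why: BBr3 cleavage of aryl methyl ethers (Lewis-acid dealkylation) frees the hydroquinone while nitrile and ketone only complex reversibly and no stereocenter is affected.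

**Step 11**
Reactants: 17 3-[(1S,4aR,5S,6S,8aR)-5-[(2,5-dihydroxy-3-methylphenyl)methyl]-5,6,8a-trimethyl-2-oxodecahydronaphthalen-1-yl]propanenitrile
Product: 19 methyl 3-[(1S,4aR,5S,6S,8aR)-5-[(2,5-dihydroxy-3-methylphenyl)methyl]-5,6,8a-trimethyl-2-oxodecahydronaphthalen-1-yl]propanoate, via methyl imidate hydrochloride 18 (not isolated)
Conditions: AcCl (30 equiv), MeOH, 0 °C to rt, 24 h; then H2O, rt, 2 h
Reagents that add atoms: methanol, CO; water, O
Why: Pinner reaction (nitrile to imidate hydrochloride, then hydrolysis to the methyl ester) under acidic conditions that protect the hydroquinone from oxidation and leave the equatorial side chain at the ketone α-carbon in its thermodynamic configuration.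

**Compound list**
1 | nerol, (2Z)-3,7-dimethylocta-2,6-dien-1-ol | CC(C)=CCC/C(C)=C\CO | starting material
2 | neryl bromide, (2Z)-1-bromo-3,7-dimethylocta-2,6-diene | CC(C)=CCC/C(C)=C\CBr | intermediate
3 | 4-methoxy-2-methylphenol | COc1ccc(O)c(C)c1 | starting material
4 | 2-[(2Z)-3,7-dimethylocta-2,6-dien-1-yl]-4-methoxy-6-methylphenol (not isolated) | COc1cc(C)c(O)c(C/C=C(C)\CCC=C(C)C)c1 | intermediate
5 | 1-[(2Z)-3,7-dimethylocta-2,6-dien-1-yl]-2,5-dimethoxy-3-methylbenzene | COc1cc(C)c(OC)c(C/C=C(C)\CCC=C(C)C)c1 | intermediate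
6 | (2E,6Z)-8-(2,5-dimethoxy-3-methylphenyl)-2,6-dimethylocta-2,6-dien-1-ol | COc1cc(C)c(OC)c(C/C=C(C)\CC/C=C(\C)CO)c1 | intermediate
7 | 1-[(2Z,6E)-8-bromo-3,7-dimethylocta-2,6-dien-1-yl]-2,5-dimethoxy-3-methylbenzene | COc1cc(C)c(OC)c(C/C=C(C)\CC/C=C(\C)CBr)c1 | intermediate
8 | prenyl chloride, 1-chloro-3-methylbut-2-ene | CC(C)=CCCl | starting material
9 | prenylbarium chloride, (3-methylbut-2-en-1-yl)barium chloride (not isolated) | CC(C)=CC[Ba]Cl | intermediate
10 | 2,5-dimethoxy-3-methyl-1-[(2Z,6E)-3,7,11-trimethyldodeca-2,6,10-trien-1-yl]benzene | COc1cc(C)c(OC)c(C/C=C(C)\CC/C=C(\C)CCC=C(C)C)c1 | intermediate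
11 | (2E,6E,10Z)-12-(2,5-dimethoxy-3-methylphenyl)-2,6,10-trimethyldodeca-2,6,10-trien-1-ol | COc1cc(C)c(OC)c(C/C=C(C)\CC/C=C(\C)CC/C=C(\C)CO)c1 | intermediate
12 | [(2R,3R)-3-[(3E,7Z)-9-(2,5-dimethoxy-3-methylphenyl)-3,7-dimethylnona-3,7-dien-1-yl]-2-methyloxiran-2-yl]methanol | COc1cc(C)c(OC)c(C/C=C(C)\CC/C=C(\C)CC[C@H]2O[C@]2(C)CO)c1 | intermediate
13 | trifluoromethanesulfonate of 12, same (2R,3R)-epoxide (not isolated) | COc1cc(C)c(OC)c(C/C=C(C)\CC/C=C(\C)CC[C@H]2O[C@]2(C)COS(=O)(=O)C(F)(F)F)c1 | intermediate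
14 | 3-[(2R,3R)-3-[(3E,7Z)-9-(2,5-dimethoxy-3-methylphenyl)-3,7-dimethylnona-3,7-dien-1-yl]-2-methyloxiran-2-yl]propanenitrile | COc1cc(C)c(OC)c(C/C=C(C)\CC/C=C(\C)CC[C@H]2O[C@]2(C)CCC#N)c1 | intermediate
15 | trans-decalin C8 carbocation: 3α-O–BF3(−), 4α-methyl, 4β-(2-cyanoethyl), 5β-H, 10α-methyl, 9β-arylmethyl, 9α-H (not isolated) | F[B-](F)(F)O[C@@H]1CC[C@@]2(C)[C@@H](Cc3cc(OC)cc(C)c3OC)[C+](C)CC[C@@H]2[C@@]1(C)CCC#N | intermediate
16 | 3-[(1S,4aR,5S,6S,8aR)-5-[(2,5-dimethoxy-3-methylphenyl)methyl]-5,6,8a-trimethyl-2-oxodecahydronaphthalen-1-yl]propanenitrile (decalin: 3-oxo, 4α-chain, 5α-Me, 10β-H, 9α-Me, 9β-arylmethyl, 8β-Me) | N#CCC[C@@H]1C(=O)CC[C@H]2[C@@]1(C)CC[C@H](C)[C@]2(C)Cc1cc(OC)cc(C)c1OC | intermediate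
17 | 3-[(1S,4aR,5S,6S,8aR)-5-[(2,5-dihydroxy-3-methylphenyl)methyl]-5,6,8a-trimethyl-2-oxodecahydronaphthalen-1-yl]propanenitrile | N#CCC[C@@H]1C(=O)CC[C@H]2[C@@]1(C)CC[C@H](C)[C@]2(C)Cc1cc(O)cc(C)c1O | intermediate
18 | methyl imidate hydrochloride of 17 (not isolated) | COC(=[NH2+])CC[C@@H]1C(=O)CC[C@H]2[C@@]1(C)CC[C@H](C)[C@]2(C)Cc1cc(O)cc(C)c1O.[Cl-] | intermediate
19 | methyl 3-[(1S,4aR,5S,6S,8aR)-5-[(2,5-dihydroxy-3-methylphenyl)methyl]-5,6,8a-trimethyl-2-oxodecahydronaphthalen-1-yl]propanoate (CNP0535359.1) | COC(=O)CC[C@@H]1C(=O)CC[C@H]2[C@@]1(C)CC[C@H](C)[C@]2(C)Cc1cc(O)cc(C)c1O | target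

**Totals**
Total steps: 11. Longest linear sequence: 11 steps (nerol 1 to 19).

**Steps most likely to fail**

Step 9 (cascade). The epoxide may rearrange to an acyclic ketone or add fluoride before it cyclizes. The cascade may stop by proton loss. The electron-rich arene may trap the C8 cation. H9 is equatorial in cation 15, so its shift needs a twisted ring B; a competing Δ8(9)-alkene would erase the C8 control. The fallback sets out from 14 and comes back at 16, and separates ring formation from rearrangement. MeAlCl2 (3 equiv) in CH2Cl2 at −94 to −78 °C closes both rings and stops by proton loss. This gives the trisubstituted-alkene alcohol F1 together with the exocyclic-methylene alcohol F2. Both are then protonated at the alkene by TfOH (0.2 equiv) in HFIP–CH2Cl2 at −40 to 0 °C and run through the same shift sequence to 16. This cures failures of the cyclization stage; it does not cure loss of C8 control.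

Step 5 (allylbarium coupling). Activated barium is demanding to prepare, and homocoupling or branched isomers would be hard to separate. The fallback sets out from 7 and comes back at 10. Prenyl bromide and PhSO2Na in DMF give 3-methylbut-2-en-1-yl phenyl sulfone F3. F3 is deprotonated with n-BuLi in THF at −78 °C and alkylated in the same flask by 7 to give the C9 sulfone F4. LiBHEt3 with PdCl2(dppp) (5 mol%) in THF at 0 °C removes the sulfonyl group without moving the alkenes and gives 10.

Step 2 (phenoxide C-allylation). O-allylation and SN2′ attack compete, so the yield may be low. The fallback sets out from 3 and comes back at 5. NBS in MeCN at 0 °C brominates ortho to the hydroxyl to give 2-bromo-4-methoxy-6-methylphenol F5. MeI and K2CO3 in acetone give 1-bromo-2,5-dimethoxy-3-methylbenzene F6. Bromine–lithium exchange with n-BuLi in THF at −78 °C gives (2,5-dimethoxy-3-methylphenyl)lithium F7. With CuBr·SMe2 (10 mol%) F7 couples with neryl bromide 2 at −78 to 0 °C by direct SN2 to give 5.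

**Further compounds**
F1 | step 9 | bicyclic alkenol with decalin C7=C8 alkene: 3α-hydroxy, 4α-methyl, 4β-(2-cyanoethyl), 5β-H, 10α-methyl, 9β-(2,5-dimethoxy-3-methylbenzyl), 9α-H | O[C@@H]1CC[C@@]2(C)[C@@H](Cc3cc(OC)cc(C)c3OC)C(C)=CC[C@@H]2[C@@]1(C)CCC#N
F2 | step 9 | exocyclic C8-methylene isomer of F1, same stereocenters | O[C@@H]1CC[C@@]2(C)[C@@H](Cc3cc(OC)cc(C)c3OC)C(=C)CC[C@@H]2[C@@]1(C)CCC#N
F3 | step 5 | 3-methylbut-2-en-1-yl phenyl sulfone | CC(C)=CCS(=O)(=O)c1ccccc1
F4 | step 5 | 2,5-dimethoxy-3-methyl-1-[(2Z,6E)-3,7,11-trimethyl-9-(phenylsulfonyl)dodeca-2,6,10-trien-1-yl]benzene, racemic at C9 | COc1cc(C)c(OC)c(C/C=C(C)\CC/C=C(\C)CC(C=C(C)C)S(=O)(=O)c2ccccc2)c1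
F5 | step 2 | 2-bromo-4-methoxy-6-methylphenol | COc1cc(C)c(O)c(Br)c1
F6 | step 2 | 1-bromo-2,5-dimethoxy-3-methylbenzene | COc1cc(C)c(OC)c(Br)c1
F7 | step 2 | (2,5-dimethoxy-3-methylphenyl)lithium | [Li]c1cc(OC)cc(C)c1OC
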